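**Strategy.** Everything rests on opening the C4–C5 bond of the cyclobutane C4–C5–C6–C7. C4 is a quaternary ring carbon bearing a methyl group and the oxygenated carbon C3, which is what a cyclopentanone C3–C4–C7–C6–C5 leaves behind when its carbonyl carbon is pushed out of the ring. In one operation a methoxide-triggered quasi-Favorskii shift of bridgehead C5 from C3 to C4 forms that bond, the four-membered ring and the C4 stereocentre, and turns C3 into an ester. The precursor is bicyclo[3.2.1]octanone 22: C3 ketone, exo-bromo/endo-methyl C4, C8 ketal and the complete C11 arm, with bromine placed on a monocyclic cyclopentanone before the bicycle is closed.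

Key step: step 15

Remark: target locants C1–C11 are used for every intermediate (cyclobutane C4–C5–C6–C7, carbonyl C8, methyl-bearing C10, quaternary C11); the absolute configuration comes from commercial monoacetate 1, whose acetoxy carbon becomes C6 and whose carbinol carbon becomes C3.

Remark: the shift inverts C4, so bromide must be exo (on the C6-bridge face); that face of the bicyclic enolate lies under the C11 group, so C4 is not set by bromination or equilibration of the bicycle but on cyclopentanone 17, anti to the C7 side chain (step 11).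

Remark: the target carries two angelate esters, so step 24 consumes two molecules of angelic acid, each activated as mixed anhydride 36; the second is entered among the reagents of that step.

Step 1
Reactants: 1 (1R,4S)-cis-4-acetoxycyclopent-2-en-1-ol; 2 methyl Meldrum's acid
Product: 3 allylated Meldrum's acid
Conditions: NaH, THF, 0 °C (on 2); then 1, Pd(PPh3)4 (cat.), THF, rt
Reagents that add atoms: none
Why: Tsuji–Trost allylic alkylation in which ionisation of the acetate and attack of the soft anion both occur anti to palladium, so the C6–C11 bond should form with net retention (cis to the C3 hydroxyl) at the allyl terminus remote from the hydroxyl.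

Step 2
Reactants: 3 allylated Meldrum's acid
Product: 5 bridged methyl lactone, via lactone acid 4 (not isolated)
Conditions: toluene, 100 °C; then pyridine, 115 °C
Reagents that add atoms: none
Why: Intramolecular alcoholysis of the Meldrum's acid by the cis C3 hydroxyl (loss of acetone) followed by thermal decarboxylation of the malonic half-acid should give the bridged δ-lactone, which can only close on the cis face; the C11 epimer mixture is irrelevant because C11 is re-enolised in step 3.

Step 3
Reactants: 5 bridged methyl lactone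
Product: 6 quaternary lactone
Conditions: LiN(iPr)2, THF, −78 °C; BnOCH2Cl, DMPU, −78 → −30 °C
Reagents that add atoms: benzyl chloromethyl ether, ClCOCc1ccccc1
Why: Lactone enolate alkylation in which the sofa-shaped enolate of the 2-oxabicyclo[3.2.1]octenone should be attacked on the face away from the C4=C7 etheno bridge (syn to the C5 methylene bridge), which fixes the quaternary centre C11 relative to C6 (benzyloxymethyl arm = future C1, lactone carbonyl = future hydroxymethyl arm).

Step 4
Reactants: 6 quaternary lactone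
Product: 7 diol
Conditions: LiAlH4, THF, 0 °C
Reagents that add atoms: none
Why: Hydride reduction of the lactone releases the second C11 arm as a primary alcohol and C3 as an allylic alcohol without touching a stereocentre.

Step 5
Reactants: 7 diol
Product: 8 mono-silyl ether
Conditions: TBSCl, imidazole, CH2Cl2, 0 °C
Reagents that add atoms: tert-butyldimethylsilyl chloride, CC(C)(C)[Si](C)(C)Cl
Why: Silyl ether formation should be selective for the primary hydroxyl over the secondary allylic one.

Step 6
Reactants: 8 mono-silyl ether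
Product: 9 cyclopentenone
Conditions: Dess–Martin periodinane, CH2Cl2, rt
Reagents that add atoms: none
Why: Dess–Martin oxidation of the allylic alcohol gives the 4-substituted cyclopent-2-enone under neutral conditions that leave the γ-stereocentre C6 untouched.

Step 7
Reactants: 9 cyclopentenone
Product: 10 iodoenone
Conditions: I2, pyridine, CH2Cl2, rt
Reagents that add atoms: iodine, II
Why: α-Iodination of the enone by conjugate addition of pyridine, iodination of the enol and elimination places the halogen only at C4.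

Step 8
Reactants: 10 iodoenone
Product: 11 methyl enone
Conditions: Me4Sn, Pd2(dba)3 (cat.), AsPh3, CuI (cat.), NMP, 60 °C
Reagents that add atoms: tetramethylstannane, C[Sn](C)(C)C
Why: Stille cross-coupling of the 2-iodoenone installs the C4 methyl group under neutral conditions, so the enolate of step 10 will be regiodefined.

Step 9
Reactants: 12 3-bromobut-3-en-1-ol
Product: 13 bromobutenyl silyl ether
Conditions: Et3SiCl, imidazole, CH2Cl2, 0 °C
Reagents that add atoms: chlorotriethylsilane, CC[Si](CC)(CC)Cl
Why: Standard silyl protection of the primary alcohol so that the vinyl bromide can be metallated.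

Step 10
Reactants: 13 bromobutenyl silyl ether; 11 methyl enone
Product: 15 silyl enol ether, via Grignard reagent 14 (not isolated)
Conditions: Mg, THF, 40 °C (on 13); then CuBr·SMe2 (cat.), Me3SiCl, HMPA, 11, THF, −78 °C; Et3N, pentane work-up
Reagents that add atoms: chlorotrimethylsilane, C[Si](C)(C)Cl
Why: Copper-catalysed, silyl-chloride-accelerated conjugate addition of the vinyl Grignard reagent should attack C7 anti to the bulky C6 substituent (setting C7) and trap the enolate regiospecifically as the C3=C4 silyl enol ether.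

Step 11
Reactants: 15 silyl enol ether
Product: 17 bromo hydroxy ketone, via silyl-protected bromo ketone 16 (not isolated)
Conditions: NBS, THF, −78 °C; then PPTS, MeOH, 0 °C
Reagents that add atoms: N-bromosuccinimide, O=C1CCC(=O)N1Br
Why: Electrophilic bromination of the silyl enol ether should occur anti to the adjacent C7 chain, setting C4 with bromine trans and methyl cis to that chain (the future exo-Br/endo-Me arrangement), and mild acidic methanolysis then cleaves only the primary triethylsilyl ether.

Step 12
Reactants: 17 bromo hydroxy ketone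
Product: 19 bicyclic bromo ketone, via primary triflate 18 (not isolated)
Conditions: Tf2O, 2,6-lutidine, CH2Cl2, −78 °C; then LiN(SiMe3)2, THF, high dilution, −78 → −40 °C
Reagents that add atoms: none
Why: Intramolecular enolate alkylation (6-exo-tet) in which only C5 can be enolised and the tether can reach C5 only on the face of the C7 chain, which sets C5, closes the bicyclo[3.2.1]octane and leaves the C11 group syn to the C3–C4 bridge and bromine exo.

Step 13
Reactants: 19 bicyclic bromo ketone
Product: 21 diketone, via methoxy hydroperoxide 20 (not isolated)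
Conditions: O3, CH2Cl2/MeOH, −78 °C; then Me2S, −78 °C → rt
Reagents that add atoms: ozone, [O-][O+]=O
Why: Ozonolysis with reductive work-up converts the exocyclic methylene into the C8 ketone; C7 is now a bridgehead and cannot enolise, so the β-bromide is not eliminated.

Step 14
Reactants: 21 diketone
Product: 22 bromo ketone ketal
Conditions: Me3SiOCH2CH2OSiMe3, Me3SiOTf (cat.), CH2Cl2, −78 → −20 °C
Reagents that add atoms: 1,2-bis(trimethylsilyloxy)ethane, C[Si](C)(C)OCCO[Si](C)(C)C
Why: Silyl-triflate-catalysed ketalisation should take place only at C8 because the C3 carbonyl is flanked by quaternary C4 and bridgehead C5 and shielded by C11.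

Step 15
Reactants: 22 bromo ketone ketal
Product: 23 ring-contracted methyl ester
Conditions: NaOMe, MeOH/THF, 0 °C → rt
Reagents that add atoms: sodium methoxide, [Na+].[O-]C
Why: Methoxide adds to the C3 carbonyl from the endo face (the exo face is covered by C11), and the hemiketal alkoxide pushes the C3–C5 bond onto C4 while bromide leaves, a semibenzilic 1,2-shift that turns C3 into the methyl ester. The closest known reaction type is the quasi-Favorskii contraction of non-enolisable α-halo ketones in bridged and caged cyclopentanones to cyclobutanecarboxylates. The cyclobutane C4–C5–C6–C7 closes by this 1,2-alkyl shift, that is by backside displacement of bromide at C4 by the migrating bridgehead C5, a ring contraction and not an end-to-end cyclisation. The new quaternary centre C4 forms with inversion, so its configuration is dictated by the exo C–Br bond set in step 11, while C5 migrates with retention. The step needs addition and migration to beat α′-enolisation, epoxy-ether formation and loss of HBr towards the C4 methyl group: C5 is a bridgehead, the alkoxide from endo attack is cis to the exo bromide and cannot close an epoxide, and relief of the exo-Br/C11 compression should favour the shift.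

Step 16
Reactants: 23 ring-contracted methyl ester
Product: 25 methyl ketone, via α-silyl ketone 24 (not isolated)
Conditions: Me3SiCH2Li (2.2 equiv), pentane/THF, 0 °C → rt; then MeOH, rt
Reagents that add atoms: (trimethylsilyl)methyllithium, [Li]C[Si](C)(C)C
Why: Acylation of the silylmethyl carbanion by the ester gives an α-silyl ketone that is immediately deprotonated by a second equivalent, which blocks a second addition, and methanolysis of the C–Si bond then leaves the C3 methyl ketone whose methyl group is C2.

Step 17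
Reactants: 25 methyl ketone
Product: 26 hydroxy ketone
Conditions: H2 (1 atm), Pd/C, EtOAc, rt
Reagents that add atoms: none
Why: Hydrogenolysis removes the benzyl ether from the future C1 arm while the ketone, ketal and silyl ether are inert.

Step 18
Reactants: 26 hydroxy ketone
Product: 27 keto aldehyde
Conditions: Dess–Martin periodinane, CH2Cl2, rt
Reagents that add atoms: none
Why: Dess–Martin oxidation gives the non-enolisable C1 aldehyde on quaternary C11.

Step 19
Reactants: 27 keto aldehyde
Product: 28 β-hydroxy ketone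
Conditions: lithium 2,2,6,6-tetramethylpiperidide, THF, −78 °C; AcOH quench at −78 °C
Reagents that add atoms: none
Why: Intramolecular aldol addition closing the seven-membered ring, in which only the acetyl group can enolise and only C1 can accept; C2 should approach C1 past the methyl and not the silyloxymethyl substituent of C11, with the carbonyl oxygen turned away from C6 (Felkin-type, no chelation by the silyl ether), which gives the C1 configuration of the target.

Step 20
Reactants: 28 β-hydroxy ketone
Product: 29 anti diol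
Conditions: Me4NBH(OAc)3, MeCN/AcOH, −25 °C
Reagents that add atoms: none
Why: Evans–Saksena reduction, in which the C1 hydroxyl binds the borohydride and delivers hydride intramolecularly to the C3 ketone, should give the 1,3-anti diol and so set C3.

Step 21
Reactants: 29 anti diol
Product: 30 keto diol
Conditions: PPTS, acetone/H2O, 55 °C
Reagents that add atoms: water, O
Why: Mild acid-catalysed ketal hydrolysis frees the C8 ketone and should spare the hindered primary silyl ether.

Step 22
Reactants: 30 keto diol
Product: 32 enone bis-silyl ether, via tris-silylated enol ether 31 (not isolated)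
Conditions: Me3SiOTf (3.5 equiv), Et3N, CH2Cl2, 0 °C; then Pd(OAc)2, MeCN, rt
Reagents that add atoms: trimethylsilyl trifluoromethanesulfonate, C[Si](C)(C)OS(=O)(=O)C(F)(F)F
Why: Saegusa–Ito oxidation: soft enolisation can only go towards C9 because C7 is a bridgehead, the two hydroxyls are masked in the same operation, and palladium diacetate converts the silyl enol ether into the C9=C10 enone.

Step 23
Reactants: 32 enone bis-silyl ether
Product: 34 methylated keto diol, via bis-silyl ether 33 (not isolated)
Conditions: Me2CuLi (from MeLi and CuI), Et2O, −78 °C; then 1 M HCl, THF, 0 °C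
Reagents that add atoms: lithium dimethylcuprate, [Li+].C[Cu-]C
Why: Conjugate addition of the Gilman cuprate to the bicyclo[3.1.1]heptenone should deliver methyl to C10 from the open C6-bridge face because the C4 methyl group hangs over the other face, and dilute acid then cleaves the two trimethylsilyl ethers.

Step 24
Reactants: 35 angelic acid; 34 methylated keto diol
Product: 38 bis-angelate, via mixed anhydride 36 (not isolated), via C3 mono-angelate 37 (not isolated)
Conditions: 35 (4 equiv), 2,4,6-trichlorobenzoyl chloride (4 equiv), Et3N, toluene, rt; then 34, toluene, 80 °C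
Reagents that add atoms: angelic acid (second equivalent), C/C=C(/C)C(=O)O
Why: Yamaguchi-type mixed-anhydride esterification run without a nucleophilic catalyst should acylate both hindered secondary hydroxyls in turn, each consuming one molecule of 36 (C3 expected first because its neighbour C4 is tied back in the cyclobutane, then C1), while keeping the Z geometry of the angeloyl groups.

Step 25
Reactants: 38 bis-angelate
Product: 39 target
Conditions: HF·pyridine, pyridine, THF, 0 °C → rt
Reagents that add atoms: none
Why: Fluoride desilylation under buffered acidic conditions frees the primary alcohol without base-induced migration of the neighbouring C1 angelate.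

**Compound list**

1 | (1R,4S)-cis-4-acetoxycyclopent-2-en-1-ol | CC(=O)O[C@H]1C[C@@H](O)C=C1 | starting material
2 | 2,2,5-trimethyl-1,3-dioxane-4,6-dione (methyl Meldrum's acid) | CC1C(=O)OC(C)(C)OC1=O | starting material
3 | 5-[(1S,4R)-4-hydroxycyclopent-2-en-1-yl]-2,2,5-trimethyl-1,3-dioxane-4,6-dione (C6–C11 bond cis to the C3 hydroxyl) | CC1(C(=O)OC(C)(C)OC1=O)[C@H]2C[C@@H](O)C=C2 | intermediate
4 | (1R,5S)-4-methyl-3-oxo-2-oxabicyclo[3.2.1]oct-6-ene-4-carboxylic acid, both C4 epimers | O=C1C(C)(C(=O)O)[C@@H]2C=C[C@@H](C2)O1 | intermediate (not isolated)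
5 | (1R,5S)-4-methyl-2-oxabicyclo[3.2.1]oct-6-en-3-one, both C4 epimers (ring C4 is target C11) | O=C1C(C)[C@@H]2C=C[C@@H](C2)O1 | intermediate
6 | (1R,4R,5S)-4-(benzyloxymethyl)-4-methyl-2-oxabicyclo[3.2.1]oct-6-en-3-one (benzyloxymethyl syn to the methylene bridge, methyl towards the C=C bridge) | O=C1[C@@](C)(COCc3ccccc3)[C@@H]2C=C[C@@H](C2)O1 | intermediate
7 | (1R,4S)-4-[(2S)-1-(benzyloxy)-3-hydroxy-2-methylpropan-2-yl]cyclopent-2-en-1-ol | OC[C@@](C)(COCc1ccccc1)[C@H]2C[C@@H](O)C=C2 | intermediate
8 | (1R,4S)-4-[(2R)-1-(benzyloxy)-3-(tert-butyldimethylsilyloxy)-2-methylpropan-2-yl]cyclopent-2-en-1-ol | CC(C)(C)[Si](C)(C)OC[C@@](C)(COCc1ccccc1)[C@H]2C[C@@H](O)C=C2 | intermediate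
9 | (4S)-4-[(2R)-1-(benzyloxy)-3-(tert-butyldimethylsilyloxy)-2-methylpropan-2-yl]cyclopent-2-en-1-one | CC(C)(C)[Si](C)(C)OC[C@@](C)(COCc1ccccc1)[C@H]2CC(=O)C=C2 | intermediate
10 | 2-iodo derivative of 9 (iodine on C4) | CC(C)(C)[Si](C)(C)OC[C@@](C)(COCc1ccccc1)[C@H]2CC(=O)C(I)=C2 | intermediate
11 | 2-methyl derivative of 9 (C3 ketone, C4(Me)=C7, C6 stereocentre, C5 methylene) | CC(C)(C)[Si](C)(C)OC[C@@](C)(COCc1ccccc1)[C@H]2CC(=O)C(C)=C2 | intermediate
12 | 3-bromobut-3-en-1-ol | OCCC(Br)=C | starting material
13 | (3-bromobut-3-en-1-yloxy)triethylsilane | CC[Si](CC)(CC)OCCC(Br)=C | intermediate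
14 | [4-(triethylsilyloxy)but-1-en-2-yl]magnesium bromide | CC[Si](CC)(CC)OCCC(=C)[Mg]Br | intermediate (not isolated)
15 | trimethylsilyl enol ether C3(OSiMe3)=C4(Me); C7 bears the 4-(triethylsilyloxy)but-1-en-2-yl chain trans to the C6 substituent | C[Si](C)(C)OC1=C(C)[C@H](C(=C)CCO[Si](CC)(CC)CC)[C@H](C1)[C@@](C)(CO[Si](C)(C)C(C)(C)C)COCc2ccccc2 | intermediate
16 | 2-bromo-2-methylcyclopentanone, Br trans to the C7 chain and cis to the C6 substituent, chain as triethylsilyl ether | O=C1[C@@](C)(Br)[C@H](C(=C)CCO[Si](CC)(CC)CC)[C@H](C1)[C@@](C)(CO[Si](C)(C)C(C)(C)C)COCc2ccccc2 | intermediate (not isolated)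
17 | as 16 with the chain as free primary alcohol (C10–OH) | O=C1[C@@](C)(Br)[C@H](C(=C)CCO)[C@H](C1)[C@@](C)(CO[Si](C)(C)C(C)(C)C)COCc2ccccc2 | intermediate
18 | primary triflate of 17 | O=C1[C@@](C)(Br)[C@H](C(=C)CCOS(=O)(=O)C(F)(F)F)[C@H](C1)[C@@](C)(CO[Si](C)(C)C(C)(C)C)COCc2ccccc2 | intermediate (not isolated)
19 | bicyclo[3.2.1]octanone: C3 ketone, C4 exo-Br/endo-Me, C8 exocyclic methylene, C11 group on C6 syn to the C3–C4 bridge | O=C1[C@@](C)(Br)[C@H]2[C@H]([C@@H]1CCC2=C)[C@@](C)(CO[Si](C)(C)C(C)(C)C)COCc3ccccc3 | intermediate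
20 | C8 methoxy hydroperoxide from 19 (C8 epimers) | O=C1[C@@](C)(Br)[C@H]2[C@H]([C@@H]1CCC2(OC)OO)[C@@](C)(CO[Si](C)(C)C(C)(C)C)COCc3ccccc3 | intermediate (not isolated)
21 | C3,C8-diketone (otherwise as 19) | O=C1[C@@](C)(Br)[C@H]2[C@H]([C@@H]1CCC2=O)[C@@](C)(CO[Si](C)(C)C(C)(C)C)COCc3ccccc3 | intermediate
22 | key-step precursor: exo-bromo bicyclo[3.2.1]octanone with C3 ketone, C4 Br/Me, C8 ethylene ketal | O=C1[C@@](C)(Br)[C@H]2[C@H]([C@@H]1CCC23OCCO3)[C@@](C)(CO[Si](C)(C)C(C)(C)C)COCc4ccccc4 | intermediate
23 | key-step product: bicyclo[3.1.1]heptane methyl ester (C3 ester on C4, anti to the C8–C10 bridge; C4 methyl syn to it) | COC(=O)[C@]1(C)[C@@H]2[C@@H]([C@H]1C3(OCCO3)CC2)[C@@](C)(CO[Si](C)(C)C(C)(C)C)COCc4ccccc4 | intermediate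
24 | α-trimethylsilyl ketone at C3 (present as its lithium enolate) | C[Si](C)(C)CC(=O)[C@]1(C)[C@@H]2[C@@H]([C@H]1C3(OCCO3)CC2)[C@@](C)(CO[Si](C)(C)C(C)(C)C)COCc4ccccc4 | intermediate (not isolated)
25 | C3 methyl ketone (acetyl methyl is C2) | CC(=O)[C@]1(C)[C@@H]2[C@@H]([C@H]1C3(OCCO3)CC2)[C@@](C)(CO[Si](C)(C)C(C)(C)C)COCc4ccccc4 | intermediate
26 | as 25 with the C1 arm as free primary alcohol | CC(=O)[C@]1(C)[C@@H]2[C@@H]([C@H]1C3(OCCO3)CC2)[C@@](C)(CO[Si](C)(C)C(C)(C)C)CO | intermediate
27 | as 25 with C1 as aldehyde | CC(=O)[C@]1(C)[C@@H]2[C@@H]([C@H]1C3(OCCO3)CC2)[C@@](C)(CO[Si](C)(C)C(C)(C)C)C=O | intermediate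
28 | tricyclic β-hydroxy ketone: C1 carbinol (OH cis to the C11 methyl), C3 ketone | O[C@@H]1CC(=O)[C@]2(C)[C@@H]3[C@@H]([C@H]2C4(OCCO4)CC3)[C@@]1(C)CO[Si](C)(C)C(C)(C)C | intermediate
29 | C1,C3 anti diol, C8 ketal | O[C@@H]1C[C@@H](O)[C@]2(C)[C@@H]3[C@@H]([C@H]2C4(OCCO4)CC3)[C@@]1(C)CO[Si](C)(C)C(C)(C)C | intermediate
30 | C1,C3 anti diol, C8 ketone | O[C@@H]1C[C@@H](O)[C@]2(C)[C@@H]3[C@@H]([C@H]2C(=O)CC3)[C@@]1(C)CO[Si](C)(C)C(C)(C)C | intermediate
31 | C8 trimethylsilyl enol ether (C8=C9) with C1 and C3 trimethylsilyl ethers | C[Si](C)(C)O[C@@H]1C[C@@H](O[Si](C)(C)C)[C@]2(C)[C@@H]3[C@@H]([C@H]2C(O[Si](C)(C)C)=CC3)[C@@]1(C)CO[Si](C)(C)C(C)(C)C | intermediate (not isolated)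
32 | C8 ketone C9=C10 enone, C1 and C3 trimethylsilyl ethers | C[Si](C)(C)O[C@@H]1C[C@@H](O[Si](C)(C)C)[C@]2(C)[C@@H]3[C@@H]([C@H]2C(=O)C=C3)[C@@]1(C)CO[Si](C)(C)C(C)(C)C | intermediate
33 | C10-methyl ketone, C1 and C3 trimethylsilyl ethers (methyl on the C6-bridge side) | C[Si](C)(C)O[C@@H]1C[C@@H](O[Si](C)(C)C)[C@]2(C)[C@@H]3[C@@H]([C@H]2C(=O)C[C@H]3C)[C@@]1(C)CO[Si](C)(C)C(C)(C)C | intermediate (not isolated)
34 | C10-methyl keto diol, primary silyl ether | O[C@@H]1C[C@@H](O)[C@]2(C)[C@@H]3[C@@H]([C@H]2C(=O)C[C@H]3C)[C@@]1(C)CO[Si](C)(C)C(C)(C)C | intermediate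
35 | angelic acid, (Z)-2-methylbut-2-enoic acid | C/C=C(/C)C(=O)O | starting material
36 | angelic 2,4,6-trichlorobenzoic anhydride | C/C=C(/C)C(=O)OC(=O)c1c(Cl)cc(Cl)cc1Cl | intermediate (not isolated)
37 | C3 mono-angelate with free C1 hydroxyl, primary tert-butyldimethylsilyl ether | O[C@@H]1C[C@@H](OC(=O)/C(C)=C\C)[C@]2(C)[C@@H]3[C@@H]([C@H]2C(=O)C[C@H]3C)[C@@]1(C)CO[Si](C)(C)C(C)(C)C | intermediate (not isolated)
38 | C1,C3 bis-angelate, primary tert-butyldimethylsilyl ether | C/C=C(/C)C(=O)O[C@@H]1C[C@@H](OC(=O)/C(C)=C\C)[C@]2(C)[C@@H]3[C@@H]([C@H]2C(=O)C[C@H]3C)[C@@]1(C)CO[Si](C)(C)C(C)(C)C | intermediate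
39 | CNP0287707.1 | C/C=C(/C)C(=O)O[C@@H]1C[C@@H](OC(=O)/C(C)=C\C)[C@]2(C)[C@@H]3[C@@H]([C@H]2C(=O)C[C@H]3C)[C@@]1(C)CO | target

**Step count.** 25 steps in total. The longest linear sequence is 24 steps (steps 1–8 and 10–25, from 1 to 39); step 9 prepares the side-chain fragment.

**Steps most likely to fail**

Step 15. Methoxide may act as a base and remove HBr towards the C4 methyl group, or add reversibly to C3 without triggering the shift. The fallback sets out from 22 and uses irreversible hydride addition in place of alkoxide addition. LiAlH4 in Et2O (−78 °C → rt) adds to C3 from the endo face, the aluminium alkoxide undergoes the same C5 shift to the ring-contracted aldehyde F1, and this is reduced in the flask to the primary alcohol F2. Dess–Martin oxidation of F2 returns aldehyde F1 as an isolated compound, MeMgBr in THF at −78 °C gives the methyl carbinol F3 as an epimer mixture, and a second Dess–Martin oxidation gives methyl ketone 25, where the route is rejoined.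

Step 12. Bromine may be transferred from the tertiary C4 bromide to the C5 enolate, or triflic acid may be lost from the side chain, before the ring closes. The fallback sets out from 15 and carries chlorine, a much poorer halogen donor towards enolates, through the same sequence. N-Chlorosuccinimide gives the silyl-protected chloro ketone F4, and PPTS in MeOH gives the chloro hydroxy ketone F5. Tf2O with 2,6-lutidine gives the primary triflate F6, and LiN(SiMe3)2 closes it to the bicyclic chloro ketone F7. Ozonolysis through the methoxy hydroperoxide F8 gives the chloro diketone F9, and ketalisation as in step 14 gives the chloro ketone ketal F10. F10 is contracted with NaOMe in MeOH (warmer than for the bromide) to give 23.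

Step 19. Facial selectivity at C1 may be poor, or retro-aldol equilibration may erode it, in the seven-membered aldol closure. The fallback sets out from 23 and exchanges the roles of the two carbonyl partners, so that the aldol creates C3 and the hydroxyl-directed reduction then sets C1. Hydrogenolysis gives the hydroxy ester F11 and Dess–Martin oxidation the aldehyde ester F12. MeMgBr at −78 °C adds only to the aldehyde to give the carbinol ester F13, and LiAlH4 reduces this to the diol F14. Dess–Martin oxidation of both hydroxyls gives the keto aldehyde F15 (C1 acetyl, C3 formyl). Lithium 2,2,6,6-tetramethylpiperidide at −78 °C closes F15 to the β-hydroxy ketone F16 (C3 carbinol, C1 ketone), and Me4NBH(OAc)3 reduces C1 anti to the C3 hydroxyl to give 29.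

Further compounds

F1 | step 15 | ring-contracted C3 aldehyde (as 23 with CHO in place of the ester) | O=C[C@]1(C)[C@@H]2[C@@H]([C@H]1C3(OCCO3)CC2)[C@@](C)(CO[Si](C)(C)C(C)(C)C)COCc4ccccc4
F2 | step 15 | ring-contracted C3 primary alcohol | OC[C@]1(C)[C@@H]2[C@@H]([C@H]1C3(OCCO3)CC2)[C@@](C)(CO[Si](C)(C)C(C)(C)C)COCc4ccccc4
F3 | step 15 | C3 methyl carbinol, both epimers | CC(O)[C@]1(C)[C@@H]2[C@@H]([C@H]1C3(OCCO3)CC2)[C@@](C)(CO[Si](C)(C)C(C)(C)C)COCc4ccccc4
F4 | step 12 | chloro analogue of 16 | O=C1[C@@](C)(Cl)[C@H](C(=C)CCO[Si](CC)(CC)CC)[C@H](C1)[C@@](C)(CO[Si](C)(C)C(C)(C)C)COCc2ccccc2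
F5 | step 12 | chloro analogue of 17 | O=C1[C@@](C)(Cl)[C@H](C(=C)CCO)[C@H](C1)[C@@](C)(CO[Si](C)(C)C(C)(C)C)COCc2ccccc2
F6 | step 12 | chloro analogue of 18 | O=C1[C@@](C)(Cl)[C@H](C(=C)CCOS(=O)(=O)C(F)(F)F)[C@H](C1)[C@@](C)(CO[Si](C)(C)C(C)(C)C)COCc2ccccc2
F7 | step 12 | chloro analogue of 19 | O=C1[C@@](C)(Cl)[C@H]2[C@H]([C@@H]1CCC2=C)[C@@](C)(CO[Si](C)(C)C(C)(C)C)COCc3ccccc3
F8 | step 12 | chloro analogue of 20 | O=C1[C@@](C)(Cl)[C@H]2[C@H]([C@@H]1CCC2(OC)OO)[C@@](C)(CO[Si](C)(C)C(C)(C)C)COCc3ccccc3
F9 | step 12 | chloro analogue of 21 | O=C1[C@@](C)(Cl)[C@H]2[C@H]([C@@H]1CCC2=O)[C@@](C)(CO[Si](C)(C)C(C)(C)C)COCc3ccccc3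
F10 | step 12 | chloro analogue of 22 | O=C1[C@@](C)(Cl)[C@H]2[C@H]([C@@H]1CCC23OCCO3)[C@@](C)(CO[Si](C)(C)C(C)(C)C)COCc4ccccc4
F11 | step 19 | hydroxy ester (23 without the benzyl group) | COC(=O)[C@]1(C)[C@@H]2[C@@H]([C@H]1C3(OCCO3)CC2)[C@@](C)(CO[Si](C)(C)C(C)(C)C)CO
F12 | step 19 | C1 aldehyde, C3 methyl ester | COC(=O)[C@]1(C)[C@@H]2[C@@H]([C@H]1C3(OCCO3)CC2)[C@@](C)(CO[Si](C)(C)C(C)(C)C)C=O
F13 | step 19 | C1 methyl carbinol (both epimers), C3 methyl ester | COC(=O)[C@]1(C)[C@@H]2[C@@H]([C@H]1C3(OCCO3)CC2)[C@@](C)(CO[Si](C)(C)C(C)(C)C)C(C)O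
F14 | step 19 | diol: C3 hydroxymethyl, C1 methyl carbinol | OC[C@]1(C)[C@@H]2[C@@H]([C@H]1C3(OCCO3)CC2)[C@@](C)(CO[Si](C)(C)C(C)(C)C)C(C)O
F15 | step 19 | keto aldehyde: C3 formyl, C1 acetyl | O=C[C@]1(C)[C@@H]2[C@@H]([C@H]1C3(OCCO3)CC2)[C@@](C)(CO[Si](C)(C)C(C)(C)C)C(C)=O
F16 | step 19 | tricyclic β-hydroxy ketone with C3 carbinol and C1 ketone | O=C1C[C@@H](O)[C@]2(C)[C@@H]3[C@@H]([C@H]2C4(OCCO4)CC3)[C@@]1(C)CO[Si](C)(C)C(C)(C)C
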